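**Retrosynthetic overview**

- Target ⇒ prostaglandin E1 by saturation of C13=C14 ⇒ prostaglandin H1, whose 9,11-endoperoxide is opened to the 9-ketone and the 11α-alcohol.
- Key disconnection of prostaglandin H1: C8–C12, C9–O and C11–O (one O2) and C15–O (a second O2), back to all-cis icosa-8,11,14-trienoic acid. The dioxolane closes first and the cyclopentane second, both in the one enzymatic step; the dioxolane is opened afterwards.
- Feature on which the plan rests: the cyclopentane C8–C12 with oxygens on C9 and C11 in a cis-1,3 relation, trans chains on C8 and C12, and the 15S carbinol two carbons beyond C12. This is the pattern cyclooxygenase writes onto a C20 8,11,14-triene, and the C13–C14 ethylene unit of the target is the one alkene that cascade leaves.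
- Triene ⇒ icosa-8,11,14-triynoic acid (threefold cis-semihydrogenation) ⇒ two copper-catalysed alkynyl–propargyl couplings forming C13–C14 and C9–C10 from hept-1-yne, 1,4-dichlorobut-2-yne and non-8-ynoic acid.

Key step: step 4

Assumption: purified ovine COX-1 and recombinant human microsomal PGE synthase-1 are taken as purchasable biocatalysts, and steps 4 to 6 are run on milligram scale in repeated batches, because the cyclooxygenase inactivates itself during turnover and the endoperoxide is short-lived in water.

**Step 1**
Reactants: 1 hept-1-yne; 2 1,4-dichlorobut-2-yne
Product: 4 1-chloroundeca-2,5-diyne, via hept-1-ynylmagnesium bromide 3 (not isolated)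
Conditions: EtMgBr (1.0 equiv), THF, 0 to 40 °C; then CuI (5 mol %), 2 (3 equiv), THF, reflux; aq NH4Cl; distillation under reduced pressure
Reagents that add atoms: none
Why: Deprotonation gives the alkynyl Grignard 3, which transmetalates to a monovalent copper acetylide and displaces one primary propargylic chloride of 2 by SN2 (copper-catalysed alkynyl–propargyl coupling), the excess of the symmetrical dichloride keeping the second chloride for step 2; no stereocentre is formed.

**Step 2**
Reactants: 5 non-8-ynoic acid; 4 1-chloroundeca-2,5-diyne
Product: 7 icosa-8,11,14-triynoic acid, via non-8-ynoic acid bis(bromomagnesium) salt 6 (not isolated)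
Conditions: EtMgBr (2.0 equiv), THF, 0 °C to rt; CuI (10 mol %), then 4, THF, rt to 50 °C; cold 1 M HCl; crystallization under Ar, stored cold
Reagents that add atoms: none
Why: Two equivalents of the Grignard base mask the acid as its magnesium carboxylate and metalate the alkyne, and the acetylide carbon of 6 then displaces the propargylic chloride of 4 under monovalent copper catalysis (the same SN2 alkynyl–propargyl coupling), which assembles the methylene-interrupted C20 triyne without any stereocentre.

**Step 3**
Reactants: 7 icosa-8,11,14-triynoic acid
Product: 8 dihomo-γ-linolenic acid, (8Z,11Z,14Z)-icosa-8,11,14-trienoic acid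
Conditions: H2 (1 atm, stopped at 3 equiv uptake), Pd/CaCO3 poisoned with Pb(OAc)2, quinoline, EtOAc, 10 °C; C18 reversed-phase chromatography under Ar
Reagents that add atoms: none
Why: Lindlar semihydrogenation, in which syn delivery of H2 from the lead-poisoned palladium surface, moderated further by quinoline and stopped at three equivalents, should turn each alkyne into a Z-alkene without touching the acid, so the three alkene geometries are fixed here.

**Step 4**
Reactants: 8 dihomo-γ-linolenic acid
Product: 10 prostaglandin H1 [(9α,11α)-epidioxy-(15S)-hydroxyprost-(13E)-enoic acid], via prostaglandin G1 9 (not isolated)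
Conditions: ovine prostaglandin-endoperoxide synthase 1 (COX-1) reconstituted with hematin (C34H33FeN4O5), hydroquinone (0.5 mM), O2-saturated 0.1 M Tris-HCl pH 8.0, 8 at 100 µM, 24 °C, 2 min; quench into Et2O/MeOH/1 M citric acid at −20 °C; fast SiO2 column at −20 °C; kept in dry acetone at −78 °C and used at once
Reagents that add atoms: dioxygen, O=O
Why: The tyrosyl radical (Tyr385) of the cyclooxygenase site removes the 13-pro-S hydrogen of 8, O2 adds to C11 of the C11–C15 pentadienyl radical, the 11-peroxyl radical adds to C9, the C8 radical so formed adds to C12 (new C8–C12 bond), the C13–C15 allyl radical takes up the second O2 at C15 and hydrogen return from the tyrosine gives hydroperoxide 9, which the heme peroxidase site reduces to the C15 alcohol at the expense of hydroquinone. The reaction type is the known prostaglandin-endoperoxide synthase bis-dioxygenation of all-cis C20 polyenoic acids, for which 8 is a natural substrate; in radical terms it is a peroxyl-radical cyclization cascade. The 1,2-dioxolane (C9, C10, C11 and the two oxygens) closes 5-exo-trig by attack of the peroxyl oxygen on C9, and the cyclopentane (C8–C12) closes 5-exo-trig by attack of the C8 radical on C12, which together give the 2,3-dioxabicyclo[2.2.1]heptane. C11 is set by entry of O2 on the face opposite to the abstracted hydrogen, C9 by the bicyclic constraint that places both oxygens on one face, C8 and C12 by the bent substrate conformation in the enzyme channel that puts the two chains trans (carboxyl chain on the peroxide face, C13 chain on the other), and C15 (S) by delivery of O2 to one face of the allyl radical with C13=C14 emerging E. The step needs hydrogen abstraction at C13 and not at the other doubly allylic position C10, and a trans ring substitution that the same radical cascade free in solution does not give; both are secured by the protein, which anchors the carboxylate and places C13 at the tyrosyl radical, while the substrate supplies the all-cis 8,11,14-triene and has no further alkene that could divert the radicals.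

**Step 5**
Reactants: 10 prostaglandin H1
Product: 11 prostaglandin E1, (11α,13E,15S)-11,15-dihydroxy-9-oxoprost-13-enoic acid
Conditions: recombinant human microsomal PGE synthase-1 (membrane fraction), glutathione (2.5 mM), 0.1 M potassium phosphate pH 7.4, 10 added in acetone, 4 to 24 °C, 5 min; citric acid to pH 3.5, EtOAc; C18 reversed-phase chromatography
Reagents that add atoms: none
Why: The glutathione-dependent endoperoxide E-isomerase effects a Kornblum–DeLaMare-type heterolysis of the O–O bond with removal of the C9 hydrogen, so that C9 becomes the ketone and the C11 oxygen the 11α-alcohol, the enzyme imposing the regiochemistry that buffer alone does not; C8, C11, C12 and C15 are not touched and glutathione is regenerated.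

**Step 6**
Reactants: 11 prostaglandin E1
Product: 12 13,14-dihydro-PGE1, 7-[(1R,2R,3R)-3-hydroxy-2-[(3S)-3-hydroxyoctyl]-5-oxocyclopentyl]heptanoic acid
Conditions: H2 (1 atm, stopped at 1 equiv uptake), 5% Pd/C, EtOAc, 0 °C to rt; filtration through Celite; C18 reversed-phase chromatography
Reagents that add atoms: none
Why: Heterogeneous catalytic hydrogenation of the single unhindered trans-disubstituted C13=C14 alkene under neutral conditions, in which C13 and C14 become methylenes so that no stereocentre is formed, the ketone, acid and alcohols are inert at 1 atm, and low temperature with stopped uptake should limit allylic C15–O hydrogenolysis, dehydration of the β-hydroxy ketone and epimerization at C8.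

**Compound list**

1 | hept-1-yne | CCCCCC#C | starting material
2 | 1,4-dichlorobut-2-yne | ClCC#CCCl | starting material
3 | hept-1-ynylmagnesium bromide | CCCCCC#C[Mg]Br | intermediate
4 | 1-chloroundeca-2,5-diyne | CCCCCC#CCC#CCCl | intermediate
5 | non-8-ynoic acid | C#CCCCCCCC(=O)O | starting material
6 | non-8-ynoic acid bis(bromomagnesium) salt, bromomagnesium 9-(bromomagnesio)non-8-ynoate | Br[Mg]C#CCCCCCCC(=O)O[Mg]Br | intermediate
7 | icosa-8,11,14-triynoic acid | CCCCCC#CCC#CCC#CCCCCCCC(=O)O | intermediate
8 | dihomo-γ-linolenic acid, (8Z,11Z,14Z)-icosa-8,11,14-trienoic acid | CCCCC/C=C\C/C=C\C/C=C\CCCCCCC(=O)O | intermediate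
9 | prostaglandin G1, (9α,11α)-epidioxy-(15S)-hydroperoxyprost-(13E)-enoic acid | CCCCC[C@H](OO)/C=C/[C@H]1[C@H]2C[C@H](OO2)[C@@H]1CCCCCCC(=O)O | intermediate
10 | prostaglandin H1, (9α,11α)-epidioxy-(15S)-hydroxyprost-(13E)-enoic acid | CCCCC[C@H](O)/C=C/[C@H]1[C@H]2C[C@H](OO2)[C@@H]1CCCCCCC(=O)O | intermediate
11 | prostaglandin E1, (11α,13E,15S)-11,15-dihydroxy-9-oxoprost-13-enoic acid | CCCCC[C@H](O)/C=C/[C@H]1[C@H](O)CC(=O)[C@@H]1CCCCCCC(=O)O | intermediate
12 | 13,14-dihydro-PGE1, (11α,15S)-11,15-dihydroxy-9-oxoprostanoic acid | CCCCC[C@H](O)CC[C@H]1[C@H](O)CC(=O)[C@@H]1CCCCCCC(=O)O | target

**Step count**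

Total: 6 steps. Longest linear sequence: 6 steps (1 → 4 → 7 → 8 → 10 → 11 → 12); the branch from 5 joins at step 2.

**Steps most likely to fail**

Step 4. The cyclooxygenase may inactivate itself before the substrate is consumed, singly oxygenated hydroxy acids may leak from the site, and the endoperoxide may decay during the cold extraction and chromatography. The fallback sets out from 8 and comes back at 11. It replaces isolation of the endoperoxide by a coupled cascade: 8 is incubated with ram seminal-vesicle microsomes, which carry COX-1 together with the glutathione-dependent E-isomerase, in O2-saturated phosphate buffer pH 8 with glutathione and hydroquinone at 37 °C. Compounds 9 and 10 are then consumed as they form and 11 is extracted directly. This fallback makes no compound outside the list (F0).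

Step 5. While the endoperoxide waits for the isomerase, the uncatalysed rearrangement to the 11-keto-9-hydroxy isomer and the fragmentation with loss of malondialdehyde may compete. The fallback sets out from 10 and comes back at 11 by reduction and redox adjustment with known prostaglandin chemistry. Ph3P in Et2O at 0 °C, which can also serve as the quench of step 4, should reduce the O–O bond to give prostaglandin F1α F1. Me3SiNEt2 in acetone at −45 °C should silylate the acid and the unhindered C11 and C15 hydroxyls but not the C9 hydroxyl, which is screened by the cis carboxyl chain, giving the trimethylsilyl ester 11,15-bis(trimethylsilyl) ether of prostaglandin F1α F2. Collins oxidation with CrO3·2C5H5N in CH2Cl2 at −20 to 0 °C should then give the tris-silylated prostaglandin E1 F3, and MeOH/H2O/AcOH at rt removes the three silyl groups to return 11.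

Step 6. On the palladium surface the allylic C15–O bond may be hydrogenolysed, the allylic alcohol may isomerize to the 15-ketone, and an acidic catalyst batch may dehydrate the β-hydroxy ketone. The fallback sets out from 11 and comes back at 12. It changes the reductant class to a metal-free concerted hydrogen transfer: diimide, generated from dipotassium azodicarboxylate and AcOH in MeOH at 0 °C to rt, should add H2 syn to C13=C14 only, with no path to hydrogenolysis or allylic isomerization. This fallback makes no compound outside the list (F0).

**Further compounds**

F0 | step 4 | none | none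
F1 | step 5 | prostaglandin F1α, (9α,11α,13E,15S)-9,11,15-trihydroxyprost-13-enoic acid | CCCCC[C@H](O)/C=C/[C@H]1[C@H](O)C[C@H](O)[C@@H]1CCCCCCC(=O)O
F2 | step 5 | trimethylsilyl (9α,11α,13E,15S)-9-hydroxy-11,15-bis(trimethylsilyloxy)prost-13-enoate | CCCCC[C@H](O[Si](C)(C)C)/C=C/[C@H]1[C@H](O[Si](C)(C)C)C[C@H](O)[C@@H]1CCCCCCC(=O)O[Si](C)(C)C
F3 | step 5 | trimethylsilyl (11α,13E,15S)-9-oxo-11,15-bis(trimethylsilyloxy)prost-13-enoate | CCCCC[C@H](O[Si](C)(C)C)/C=C/[C@H]1[C@H](O[Si](C)(C)C)CC(=O)[C@@H]1CCCCCCC(=O)O[Si](C)(C)C
F0 | step 6 | none | none
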